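**Plan**

- Retrosynthesis: first remove the two benzyl ethers from the catechol. Then cut the CH2–CH2 bond between C4 and C5 of the octadecyl chain (counted from the ester oxygen) into two primary alkyl radicals, each traced back to a carboxylic acid one carbon longer, activated as its N-hydroxyphthalimide ester. Last, cut the ester O–CH2 bond of the short fragment to 2,3-bis(benzyloxy)benzoic acid and tert-butyl 5-bromopentanoate.
- Enabling feature: the chain is an unbranched (CH2)17 unit. C4 and C5 are both primary methylenes with only CH2 neighbours, so each is a primary radical reachable by loss of CO2 (from pentadecanoic acid and from a 5-(aroyloxy)pentanoic acid). The only ring, the benzene ring of the 2,3-dihydroxybenzoate, lies behind the ester, and its O-2/O-3 catechol is masked as benzyl ethers.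
- Forward: the aryl ester is made on the C5 acid, both acids become redox-active esters, the chain is joined by a Ni-electrocatalytic doubly decarboxylative C(sp3)–C(sp3) coupling, and hydrogenolysis frees the catechol.
- Stereochemistry: the target has no stereocentre and no stereogenic alkene, so nothing has to be set.

Key step: step 5

Remark: the target is achiral, so "single enantiomer" needs no stereocontrol; 2,3-bis(benzyloxy)benzoic acid, tert-butyl 5-bromopentanoate, pentadecanoic acid and N-hydroxyphthalimide are assumed to be catalogue chemicals.

**Route**

Step 1
Reactants: 1 2,3-bis(benzyloxy)benzoic acid; 2 tert-butyl 5-bromopentanoate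
Product: 3 tert-butyl 5-{[2,3-bis(benzyloxy)benzoyl]oxy}pentanoate
Conditions: K2CO3, KI (cat.), DMF, 50 °C
Reagents that add atoms: none
Why: SN2 O-alkylation of the carboxylate by an unhindered primary bromide (carboxylate esterification) should be clean because the phenols are already benzylated and the tert-butyl ester is inert to carbonate.

Step 2
Reactants: 3 tert-butyl 5-{[2,3-bis(benzyloxy)benzoyl]oxy}pentanoate
Product: 4 5-{[2,3-bis(benzyloxy)benzoyl]oxy}pentanoic acid
Conditions: TFA/CH2Cl2 (1:4), 0 °C to rt
Reagents that add atoms: none
Why: Acidolysis of the tert-butyl ester with loss of isobutene should leave the primary alkyl benzoate and, at this acid strength and temperature, the aryl benzyl ethers untouched.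

Step 3
Reactants: 4 5-{[2,3-bis(benzyloxy)benzoyl]oxy}pentanoic acid; 5 N-hydroxyphthalimide
Product: 6 1,3-dioxoisoindolin-2-yl 5-{[2,3-bis(benzyloxy)benzoyl]oxy}pentanoate
Conditions: DIC, DMAP (cat.), CH2Cl2, rt
Reagents that add atoms: none
Why: Carbodiimide (Steglich-type) coupling of the free acid with the N-hydroxy imide should give the redox-active ester, since no competing nucleophile is present.

Step 4
Reactants: 7 pentadecanoic acid; 5 N-hydroxyphthalimide
Product: 8 1,3-dioxoisoindolin-2-yl pentadecanoate
Conditions: DIC, DMAP (cat.), CH2Cl2, rt
Reagents that add atoms: none
Why: The same carbodiimide esterification on a plain fatty acid should give a crystalline redox-active ester.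

Step 5
Reactants: 6 1,3-dioxoisoindolin-2-yl 5-{[2,3-bis(benzyloxy)benzoyl]oxy}pentanoate; 8 1,3-dioxoisoindolin-2-yl pentadecanoate (3 equiv)
Product: 9 octadecyl 2,3-bis(benzyloxy)benzoate
Conditions: NiCl2·6H2O (20 mol %), 2,2':6',2''-terpyridine (20 mol %), AgNO3 (0.3 equiv), DMF, Mg(+)/RVC(−), undivided cell, constant current, rt
Reagents that add atoms: none
Why: Cathodically generated low-valent terpyridine–nickel, at a cathode coated in situ with silver nanoparticles, should transfer single electrons to both N-acyloxyphthalimides, whose radical anions fragment with loss of phthalimide anion and CO2 to the tetradecyl and 4-(aroyloxy)butyl primary radicals; capture of the two radicals at nickel gives a dialkylnickel(III) species that reductively eliminates the CH2–CH2 bond, the Mg anode supplying the two electrons. The closest known reaction type is the Ni-electrocatalytic doubly decarboxylative C(sp3)–C(sp3) cross-coupling of two redox-active esters, which covers primary–primary pairs. No ring is closed and no stereocentre is formed. The selectivity needed is cross- over homo-coupling, which is statistical for two unhindered primary partners; it is secured by the threefold excess of cheap 8, so that 6 is consumed mainly as cross-product, and by the large polarity gap between octacosane, monoester 9 and the diester homodimer, which should make chromatography simple. The benzoate ester and the aryl benzyl ethers lie outside the reduction window of the redox-active esters and carry no acidic O–H (the reason for masking the catechol), and the ester oxygen is δ to the radical centre, so no β-scission or acyloxy shift is available.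

Step 6
Reactants: 9 octadecyl 2,3-bis(benzyloxy)benzoate
Product: 10 Gentiside E (octadecyl 2,3-dihydroxybenzoate)
Conditions: H2 (1 atm), 10 % Pd/C, EtOAc/THF, rt
Reagents that add atoms: none
Why: Catalytic hydrogenolysis of the two aryl benzyl ethers should free the catechol without touching the alkyl benzoate or the saturated chain, and a non-alcoholic solvent excludes transesterification.

**Compound list**

1 | 2,3-bis(benzyloxy)benzoic acid | O=C(O)c1cccc(OCc2ccccc2)c1OCc1ccccc1 | starting material
2 | tert-butyl 5-bromopentanoate | CC(C)(C)OC(=O)CCCCBr | starting material
3 | tert-butyl 5-{[2,3-bis(benzyloxy)benzoyl]oxy}pentanoate | CC(C)(C)OC(=O)CCCCOC(=O)c1cccc(OCc2ccccc2)c1OCc1ccccc1 | intermediate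
4 | 5-{[2,3-bis(benzyloxy)benzoyl]oxy}pentanoic acid | OC(=O)CCCCOC(=O)c1cccc(OCc2ccccc2)c1OCc1ccccc1 | intermediate
5 | N-hydroxyphthalimide | O=C1c2ccccc2C(=O)N1O | starting material
6 | 1,3-dioxoisoindolin-2-yl 5-{[2,3-bis(benzyloxy)benzoyl]oxy}pentanoate | O=C(CCCCOC(=O)c1cccc(OCc2ccccc2)c1OCc1ccccc1)ON1C(=O)c2ccccc2C1=O | intermediate
7 | pentadecanoic acid | CCCCCCCCCCCCCCC(=O)O | starting material
8 | 1,3-dioxoisoindolin-2-yl pentadecanoate | CCCCCCCCCCCCCCC(=O)ON1C(=O)c2ccccc2C1=O | intermediate
9 | octadecyl 2,3-bis(benzyloxy)benzoate | CCCCCCCCCCCCCCCCCCOC(=O)c1cccc(OCc2ccccc2)c1OCc1ccccc1 | intermediate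
10 | Gentiside E (octadecyl 2,3-dihydroxybenzoate) | CCCCCCCCCCCCCCCCCCOC(=O)c1cccc(O)c1O | target

**Step count**

Total steps: 6. Longest linear sequence: 5 (steps 1, 2, 3, 5, 6).

**Steps most likely to fail**

Step 5. The two primary radicals may pair statistically so that 6 is lost to its homodimer, or the alkylnickel intermediates may be diverted to reduction (alkane) or β-hydride elimination (alkene). The fallback replaces radical pairing by a polarity-defined two-electron coupling of the same two carbons. It sets out from 1: alkylation with excess 1,4-dibromobutane (BrCCCCBr; K2CO3, DMF) should give 4-bromobutyl 2,3-bis(benzyloxy)benzoate F1. Hydroboration of tetradec-1-ene (C=CCCCCCCCCCCCC) with 9-BBN in THF should give 9-tetradecyl-9-borabicyclo[3.3.1]nonane F2. An alkyl–alkyl Suzuki–Miyaura coupling of the two (Pd(OAc)2, PCy3, K3PO4·H2O, THF, rt) should form the same CH2–CH2 bond and returns to the route at 9.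

Step 2. The acid may partly strip the benzyl ethers (the 2-benzyloxy group is assisted by the neighbouring carbonyl), or the tert-butyl cation may alkylate the electron-rich ring. The fallback avoids any carboxyl protecting group and reaches the acid by adjusting the oxidation level. It sets out from 1: Steglich monoesterification with excess pentane-1,5-diol (OCCCCCO; EDC, DMAP, CH2Cl2) should give 5-hydroxypentyl 2,3-bis(benzyloxy)benzoate F3. TEMPO/PhI(OAc)2 oxidation of the primary alcohol in MeCN/water should then give the acid and returns to the route at 4.

Step 6. Hydrogenolysis may stall through catalyst poisoning by traces of nickel, silver or halide carried over from the electrolysis, or through slow cleavage of the shielded 2-O-benzyl group in the waxy substrate. The fallback replaces reductive cleavage on a metal surface by Lewis-acid heterolysis of the O–CH2 bonds. It sets out from 9: BCl3 with pentamethylbenzene as cation scavenger in CH2Cl2 at −78 °C should remove both benzyl groups (chelation to the ester carbonyl assists the 2-O-benzyl cleavage) and leave the alkyl ester intact. It returns to the route at 10 and makes no new compound on the way (entry F0).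

**Further compounds**

F1 | step 5 | 4-bromobutyl 2,3-bis(benzyloxy)benzoate | BrCCCCOC(=O)c1cccc(OCc2ccccc2)c1OCc1ccccc1
F2 | step 5 | 9-tetradecyl-9-borabicyclo[3.3.1]nonane | CCCCCCCCCCCCCCB1C2CCCC1CCC2
F3 | step 2 | 5-hydroxypentyl 2,3-bis(benzyloxy)benzoate | OCCCCCOC(=O)c1cccc(OCc2ccccc2)c1OCc1ccccc1
F0 | step 6 | none | none
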